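## Retrosynthetic overview

1. Locants used throughout: cyclohexene ring C5(=C10)–C6(OH)–C7–C8(O)–C9; lactone ring C8–O–C12(=O)–C11(=C13H2)–C7; C14 is the CH2O group on C10; the side chain C4(CH3)–C3–C2–C1(OAc) sits on C5.
2. Last disconnection, one operation: C6–C7 (Hosomi–Sakurai allylation) plus C9–C10 (nickel-catalysed reductive C(sp3)–C(sp2) coupling). This [3+3] annulation closes the cyclohexene ring onto a preformed butenolide (lactone ring first, carbocycle second) and gives the target directly.
3. Enabling feature: C7 and C9 flank the lactone carbinol C8, and C7 is the γ-carbon of the 2-carboxyallyl unit C13–C11=C7, so a 3-(silylmethyl)butenolide delivers it together with the exo-methylene. C6 and C10 are 1,3-related across C5, like the carbonyl and β-carbon of a (Z)-β-triflyloxy enal. The lactone stereocentre C8 controls C7 and, through it, C6.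
4. Butenolide fragment (5-iodomethyl, 3-silylmethyl): (R)-glyceraldehyde acetonide, Z-selective Horner–Wadsworth–Emmons olefination, lactonisation, iodination.
5. Enal fragment: (S)-citronellic acid (C1–C6 with C4), ozonolysis, a temporary seven-membered lactone tying C1–O to C6 (opened again by iBu2AlH), Claisen acylation (C10, C14), (Z)-enol triflate, two acylations.

Key step: step 12

Remark: 17 and 18 are drawn as open hydroxy aldehydes; the seven-membered lactols are taken to be minor tautomers.

## Route

Step 1
Reactants: 1 methyl 2-[bis(2,2,2-trifluoroethoxy)phosphoryl]acetate; 2 (iodomethyl)trimethylsilane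
Product: 3 methyl 2-[bis(2,2,2-trifluoroethoxy)phosphoryl]-3-(trimethylsilyl)propanoate (racemic)
Conditions: NaH, DMF, 0 to 50 °C
Reagents that add atoms: none
Why: C-alkylation of the stabilised phosphonate anion (SN2 at the α-silyl iodide) should give the α-substituted Still–Gennari reagent; its stereocentre is destroyed in step 2.

Step 2
Reactants: 3 methyl 2-[bis(2,2,2-trifluoroethoxy)phosphoryl]-3-(trimethylsilyl)propanoate; 4 (R)-2,2-dimethyl-1,3-dioxolane-4-carbaldehyde
Product: 5 methyl (2E)-3-[(4S)-2,2-dimethyl-1,3-dioxolan-4-yl]-2-[(trimethylsilyl)methyl]prop-2-enoate (ester cis to the dioxolane)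
Conditions: KN(SiMe3)2, 18-crown-6, THF, −78 °C
Reagents that add atoms: none
Why: The Still–Gennari variant of the Horner–Wadsworth–Emmons olefination is kinetically selective for the alkene with the ester cis to the aldehyde residue, as needed for lactonisation; the aldehyde stereocentre (future C8) is not touched at −78 °C.

Step 3
Reactants: 5 methyl (2E)-3-[(4S)-2,2-dimethyl-1,3-dioxolan-4-yl]-2-[(trimethylsilyl)methyl]prop-2-enoate
Product: 7 (5S)-5-(hydroxymethyl)-3-[(trimethylsilyl)methyl]furan-2(5H)-one, via diol 6 (not isolated)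
Conditions: TsOH·H2O (cat.), MeOH/H2O, 23 to 40 °C
Reagents that add atoms: none
Why: Acetal hydrolysis frees the diol, and the secondary hydroxyl, held cis to the ester, should close the five-membered lactone by transesterification (5-exo-trig) with C8 unchanged; the electron-poor allylsilane resists protodesilylation.

Step 4
Reactants: 7 (5S)-5-(hydroxymethyl)-3-[(trimethylsilyl)methyl]furan-2(5H)-one
Product: 8 (5S)-5-(iodomethyl)-3-[(trimethylsilyl)methyl]furan-2(5H)-one
Conditions: I2, PPh3, imidazole, CH2Cl2, 0 °C
Reagents that add atoms: iodine, II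
Why: Appel iodination of the primary alcohol (SN2 by iodide on the alkoxyphosphonium ion) under conditions too weakly basic to touch the acidic C8–H.

Step 5
Reactants: 9 (3S)-3,7-dimethyloct-6-enoic acid ((S)-citronellic acid)
Product: 11 (3S)-6-hydroxy-3-methylhexanoic acid, via aldehyde acid 10 (not isolated)
Conditions: O3, CH2Cl2/MeOH, −78 °C; then NaBH4, −78 to 0 °C; aq. HCl to pH 3
Reagents that add atoms: ozone, [O-][O+]=O
Why: Ozonolysis of the trisubstituted alkene with hydride reduction of the peroxidic intermediates removes the isopropylidene carbons and leaves C1 as a primary alcohol; the C4 stereocentre is not involved.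

Step 6
Reactants: 11 (3S)-6-hydroxy-3-methylhexanoic acid
Product: 13 (4S)-4-methyloxepan-2-one, via mixed anhydride 12 (not isolated)
Conditions: 2,4,6-Cl3C6H2COCl, Et3N, THF, 23 °C; then DMAP, toluene, 80 °C, 0.005 M
Reagents that add atoms: none
Why: Yamaguchi lactonisation (mixed anhydride, acyl transfer at high dilution) should form the seven-membered lactone, a temporary ring that masks C1–OH and holds C6 at the acid level.

Step 7
Reactants: 13 (4S)-4-methyloxepan-2-one; 14 chloroacetyl chloride
Product: 15 (4S)-3-(chloroacetyl)-4-methyloxepan-2-one (C3 epimers and enol)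
Conditions: LiN(iPr)2 (2.1 equiv), THF, −78 °C; then 14, −78 °C; AcOH
Reagents that add atoms: none
Why: Crossed Claisen acylation of the lactone lithium enolate at C5 by the acid chloride (faster than SN2 at CH2Cl) installs C10 and C14; the second equivalent of base takes up the acidic β-dicarbonyl proton, and C4 is not epimerisable.

Step 8
Reactants: 15 (4S)-3-(chloroacetyl)-4-methyloxepan-2-one
Product: 16 (3Z,4S)-3-[2-chloro-1-(trifluoromethanesulfonyloxy)ethylidene]-4-methyloxepan-2-one
Conditions: NaH, Et2O, 0 °C; then Tf2O, −78 to 0 °C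
Reagents that add atoms: trifluoromethanesulfonic anhydride, O=S(=O)(OS(=O)(=O)C(F)(F)F)C(F)(F)F
Why: O-sulfonylation of the sodium-chelated (Z)-enolate of the β-keto lactone (stereoselective enol triflate formation from β-keto esters) should place OTf cis to the lactone carbonyl, which fixes the C5=C10 geometry with the C10 leaving group cis to C6.

Step 9
Reactants: 16 (3Z,4S)-3-[2-chloro-1-(trifluoromethanesulfonyloxy)ethylidene]-4-methyloxepan-2-one
Product: 17 (2Z)-4-chloro-2-[(2S)-5-hydroxypentan-2-yl]-3-(trifluoromethanesulfonyloxy)but-2-enal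
Conditions: iBu2AlH (1.1 equiv), CH2Cl2, −78 °C; aq. potassium sodium tartrate
Reagents that add atoms: none
Why: Partial reduction of the lactone to the aluminium hemiacetal and work-up opens the temporary ring to the C6 aldehyde and the free C1–OH; enol triflate and allylic chloride are inert and the alkene geometry is retained.

Step 10
Reactants: 17 (2Z)-4-chloro-2-[(2S)-5-hydroxypentan-2-yl]-3-(trifluoromethanesulfonyloxy)but-2-enal
Product: 18 (2Z,4S)-3-formyl-7-hydroxy-4-methyl-2-(trifluoromethanesulfonyloxy)hept-2-en-1-yl 2-methylpropanoate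
Conditions: isobutyric acid, Cs2CO3, DMF, 0 °C
Reagents that add atoms: isobutyric acid, CC(C)C(=O)O
Why: SN2 displacement of the primary allylic chloride by caesium isobutyrate (carboxylate alkylation) installs the C14 ester.

Step 11
Reactants: 18 (2Z,4S)-3-formyl-7-hydroxy-4-methyl-2-(trifluoromethanesulfonyloxy)hept-2-en-1-yl 2-methylpropanoate
Product: 19 (2Z,4S)-7-acetoxy-3-formyl-4-methyl-2-(trifluoromethanesulfonyloxy)hept-2-en-1-yl 2-methylpropanoate
Conditions: AcCl, 2,4,6-collidine, CH2Cl2, −20 °C
Reagents that add atoms: acetyl chloride, CC(Cl)=O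
Why: Acylation of the primary alcohol with a hindered, non-nucleophilic pyridine base that should not add to the β-triflyloxy enal.

Step 12
Reactants: 8 (5S)-5-(iodomethyl)-3-[(trimethylsilyl)methyl]furan-2(5H)-one; 19 (2Z,4S)-7-acetoxy-3-formyl-4-methyl-2-(trifluoromethanesulfonyloxy)hept-2-en-1-yl 2-methylpropanoate
Product: 22 (4S)-4-[(3aR,4S,7aR)-4-hydroxy-3-methylidene-6-{[(2-methylpropanoyl)oxy]methyl}-2-oxo-2,3,3a,4,7,7a-hexahydro-1-benzofuran-5-yl]pentyl acetate (target), via iodo triflate silyl ether 20 (not isolated), via bicyclic silyl ether 21 (not isolated)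
Conditions: Tf2NH (10 mol %), CH2Cl2, −78 to −30 °C; then DMA, evaporation of CH2Cl2, NiBr2(dme) (20 mol %), 4,4'-di-tert-butyl-2,2'-bipyridine (24 mol %), Mn powder, 40 °C, 0.01 M; aq. citric acid
Reagents that add atoms: none
Why: Me3SiNTf2 formed in situ activates aldehyde 19, and the γ-carbon of the lactone-embedded 2-carboxyallylsilane (C7) attacks it through an open antiperiplanar transition state with transfer of silicon to oxygen (Hosomi–Sakurai allylation of a 2-(alkoxycarbonyl)allylsilane), giving the exo-methylene lactone 20 with the C6–C7 bond. C7 is set by C8, because the aldehyde enters the butenolide face anti to the CH2I group (trans lactone); C6 is set by the open transition state, in which the alkenyl residue of the aldehyde lies next to H7 and not next to ring carbon C8, which gives the syn relation of C6–O and C7–C8 found in the target. After the solvent switch, zerovalent nickel inserts into the C10–OTf bond, the C9 radical formed from the iodide is captured at the same nickel centre, and reductive elimination closes the cyclohexene ring with retention of the C5=C10 geometry (six-membered ring closure by intramolecular cross-electrophile coupling; closest known type: nickel-catalysed reductive alkyl–alkenyl coupling). The order of the two events is needed: C7 is already sp3 when the C9 radical forms, so 3-exo attack on a conjugated lactone alkene (vinyl shift) cannot compete, and intramolecular capture at nickel should outrun 5-exo addition to the tetrasubstituted alkene. Chemoselectivity for the enol triflate over the hindered allylic isobutyrate rests on the faster oxidative addition of the electron-poor C–OTf bond; acidic work-up cleaves the silyl ether of 21 to give 22.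

## Compound list

1 | methyl 2-[bis(2,2,2-trifluoroethoxy)phosphoryl]acetate | COC(=O)CP(=O)(OCC(F)(F)F)OCC(F)(F)F | starting material
2 | (iodomethyl)trimethylsilane | C[Si](C)(C)CI | starting material
3 | methyl 2-[bis(2,2,2-trifluoroethoxy)phosphoryl]-3-(trimethylsilyl)propanoate (racemic) | COC(=O)C(C[Si](C)(C)C)P(=O)(OCC(F)(F)F)OCC(F)(F)F | intermediate
4 | (R)-2,2-dimethyl-1,3-dioxolane-4-carbaldehyde | O=C[C@H]1COC(C)(C)O1 | starting material
5 | methyl (2E)-3-[(4S)-2,2-dimethyl-1,3-dioxolan-4-yl]-2-[(trimethylsilyl)methyl]prop-2-enoate | COC(=O)/C(C[Si](C)(C)C)=C\[C@H]1COC(C)(C)O1 | intermediate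
6 | methyl (2E,4S)-4,5-dihydroxy-2-[(trimethylsilyl)methyl]pent-2-enoate | COC(=O)/C(C[Si](C)(C)C)=C\[C@H](O)CO | intermediate
7 | (5S)-5-(hydroxymethyl)-3-[(trimethylsilyl)methyl]furan-2(5H)-one | O=C1O[C@H](CO)C=C1C[Si](C)(C)C | intermediate
8 | (5S)-5-(iodomethyl)-3-[(trimethylsilyl)methyl]furan-2(5H)-one | O=C1O[C@H](CI)C=C1C[Si](C)(C)C | intermediate
9 | (3S)-3,7-dimethyloct-6-enoic acid | OC(=O)C[C@@H](C)CCC=C(C)C | starting material
10 | (3S)-3-methyl-6-oxohexanoic acid | OC(=O)C[C@@H](C)CCC=O | intermediate
11 | (3S)-6-hydroxy-3-methylhexanoic acid | OC(=O)C[C@@H](C)CCCO | intermediate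
12 | (3S)-6-hydroxy-3-methylhexanoic 2,4,6-trichlorobenzoic anhydride | O=C(C[C@@H](C)CCCO)OC(=O)c1c(Cl)cc(Cl)cc1Cl | intermediate
13 | (4S)-4-methyloxepan-2-one | O=C1C[C@@H](C)CCCO1 | intermediate
14 | chloroacetyl chloride | ClCC(Cl)=O | starting material
15 | (4S)-3-(chloroacetyl)-4-methyloxepan-2-one (C3 epimers and enol) | O=C1OCCC[C@H](C)C1C(=O)CCl | intermediate
16 | (3Z,4S)-3-[2-chloro-1-(trifluoromethanesulfonyloxy)ethylidene]-4-methyloxepan-2-one | ClC/C(OS(=O)(=O)C(F)(F)F)=C1/C(=O)OCCC[C@@H]1C | intermediate
17 | (2Z)-4-chloro-2-[(2S)-5-hydroxypentan-2-yl]-3-(trifluoromethanesulfonyloxy)but-2-enal | O=C/C(=C(\OS(=O)(=O)C(F)(F)F)CCl)[C@@H](C)CCCO | intermediate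
18 | (2Z,4S)-3-formyl-7-hydroxy-4-methyl-2-(trifluoromethanesulfonyloxy)hept-2-en-1-yl 2-methylpropanoate | O=C/C(=C(\OS(=O)(=O)C(F)(F)F)COC(=O)C(C)C)[C@@H](C)CCCO | intermediate
19 | (2Z,4S)-7-acetoxy-3-formyl-4-methyl-2-(trifluoromethanesulfonyloxy)hept-2-en-1-yl 2-methylpropanoate | O=C/C(=C(\OS(=O)(=O)C(F)(F)F)COC(=O)C(C)C)[C@@H](C)CCCOC(C)=O | intermediate
20 | trimethylsilyl ether of the Sakurai adduct: trans-4,5-disubstituted 5-(iodomethyl)-3-methylideneoxolan-2-one carrying at C4 the silyloxy-bearing C6 with the (Z)-enol triflate side arm | C=C1C(=O)O[C@H](CI)[C@H]1[C@H](O[Si](C)(C)C)/C(=C(\OS(=O)(=O)C(F)(F)F)COC(=O)C(C)C)[C@@H](C)CCCOC(C)=O | intermediate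
21 | 6-O-trimethylsilyl ether of the target | C=C1C(=O)O[C@@H]2CC(COC(=O)C(C)C)=C([C@@H](C)CCCOC(C)=O)[C@@H](O[Si](C)(C)C)[C@@H]12 | intermediate
22 | (4S)-4-[(3aR,4S,7aR)-4-hydroxy-3-methylidene-6-{[(2-methylpropanoyl)oxy]methyl}-2-oxo-2,3,3a,4,7,7a-hexahydro-1-benzofuran-5-yl]pentyl acetate | C=C1C(=O)O[C@@H]2CC(COC(=O)C(C)C)=C([C@@H](C)CCCOC(C)=O)[C@@H](O)[C@@H]12 | target

## Step count and risks

Total step count: 12. Longest linear sequence: 8 steps (steps 5 to 12).

Steps most likely to fail:

Step 12. The lactone-conjugated, electron-poor allylsilane may add too slowly to the hindered α-branched enal, or the open transition state may give poor simple diastereoselection at C6. The fallback makes the C6–C7 bond through a closed transition state and corrects C6 afterwards. It sets out from 8: bromodesilylation (Br2, CH2Cl2, −78 °C) should give the allylic bromide (4S,5S)-4-bromo-5-(iodomethyl)-3-methylideneoxolan-2-one F1. Indium-mediated Barbier allylation of 19 with F1 (In powder, THF/H2O, 23 °C) should give, through a chair transition state and attack anti to CH2I, the C6-epimeric alcohol F2. Mitsunobu inversion with formic acid (PPh3, diisopropyl azodicarboxylate, THF, 0 °C) should give the formate F3, and mild methanolysis (KHCO3, MeOH, 0 °C) the free alcohol F4. F4 is cyclised under the nickel conditions of the second stage of step 12 and returns to the route at 22.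

Step 7. The strongly basic Claisen conditions may lead to O-acylation, double acylation or loss of chloride from the α-chloro ketone. The fallback sets out from 13: the enolate would be trapped (LiN(iPr)2, Me3SiCl, THF, −78 °C) as the silyl ketene acetal (4S)-4-methyl-2-(trimethylsilyloxy)-4,5,6,7-tetrahydrooxepine F5, which is C-acylated with 14 under neutral conditions (CH2Cl2, 23 °C) and returns to the route at 15.

Step 10. The carboxylate may attack the triflate-bearing β-carbon of the enal (addition–elimination) instead of the CH2Cl group, or the base may degrade the enal. The fallback sets out from 16: full reduction (iBu2AlH, 2.5 equiv, CH2Cl2, −78 to 0 °C) would give the diol (2Z)-4-chloro-2-[(2S)-5-hydroxypentan-2-yl]-3-(trifluoromethanesulfonyloxy)but-2-en-1-ol F6, whose alkene is no longer an acceptor. Caesium isobutyrate (DMF, 23 °C) then displaces the allylic chloride to give the diol ester F7, and MnO2 (CH2Cl2, 23 °C) oxidises only the allylic alcohol, returning to the route at 18.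

Further compounds
F1 | step 12 | (4S,5S)-4-bromo-5-(iodomethyl)-3-methylideneoxolan-2-one | C=C1C(=O)O[C@H](CI)[C@H]1Br
F2 | step 12 | C6 epimer of alcohol F4 (anti Barbier adduct) | C=C1C(=O)O[C@H](CI)[C@H]1[C@@H](O)/C(=C(\OS(=O)(=O)C(F)(F)F)COC(=O)C(C)C)[C@@H](C)CCCOC(C)=O
F3 | step 12 | formate of alcohol F4 (C6 inverted) | C=C1C(=O)O[C@H](CI)[C@H]1[C@H](OC=O)/C(=C(\OS(=O)(=O)C(F)(F)F)COC(=O)C(C)C)[C@@H](C)CCCOC(C)=O
F4 | step 12 | free alcohol corresponding to silyl ether 20 | C=C1C(=O)O[C@H](CI)[C@H]1[C@H](O)/C(=C(\OS(=O)(=O)C(F)(F)F)COC(=O)C(C)C)[C@@H](C)CCCOC(C)=O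
F5 | step 7 | (4S)-4-methyl-2-(trimethylsilyloxy)-4,5,6,7-tetrahydrooxepine | C[C@H]1CCCOC(O[Si](C)(C)C)=C1
F6 | step 10 | (2Z)-4-chloro-2-[(2S)-5-hydroxypentan-2-yl]-3-(trifluoromethanesulfonyloxy)but-2-en-1-ol | OC/C(=C(\OS(=O)(=O)C(F)(F)F)CCl)[C@@H](C)CCCO
F7 | step 10 | (2Z,4S)-7-hydroxy-3-(hydroxymethyl)-4-methyl-2-(trifluoromethanesulfonyloxy)hept-2-en-1-yl 2-methylpropanoate | OC/C(=C(\OS(=O)(=O)C(F)(F)F)COC(=O)C(C)C)[C@@H](C)CCCO
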